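**Retrosynthetic overview**
1. Target 16 ⇐ senecioylation of the C1 alcohol 15; the C3 isovalerate is put on at the aldol stage.
2. Cyclobutane and cyclohexenone (bicyclo[3.1.1]heptenone, formed last) ⇐ ring-contracting semipinacol 1,2-shift of the 1-silyloxy-2-endo-bromonorbornene 13.
3. Norbornene and seven-membered ring of 13 (formed together) ⇐ intramolecular Diels–Alder reaction of a 5,5-disubstituted silyloxycyclopentadiene carrying an (E)-bromoalkene on a four-carbon tether.
4. Diels–Alder precursor 11 ⇐ Mukaiyama aldol of dienol ether 7 with aldehyde 5, then aldolate-directed C-methylation (quaternary C4) and O-acylation.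
5. Aldehyde 5 ⇐ hydroxypivaldehyde 1 by Takai bromo-olefination, iridium-catalysed asymmetric allylation, silylation and oxidative cleavage. Ring order: cyclopentene (bought) → norbornene plus cycloheptane (one step) → cyclobutane/cyclohexenone (ring contraction).

Assumption: the stereodescriptors of the given SMILES are the absolute configuration. Ring carbons are called C1–C11 in the order they appear in that SMILES (C1 senecioate carbinol, C3 isovalerate carbinol, C4 quaternary C–Me, C5 and C9 the cyclobutane CH atoms next to C4, C6 carbonyl, C8 vinylic C–Me, C10 fourth cyclobutane carbon, C11 CMe2).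

**Route**

Step 1
Reactants: 1 3-hydroxy-2,2-dimethylpropanal
Product: 2 (3E)-4-bromo-2,2-dimethylbut-3-en-1-ol
Conditions: CHBr3, CrBr2, THF, 50 °C
Reagents that add atoms: bromoform BrC(Br)Br
Why: Takai–Utimoto haloolefination, in which the gem-dichromium species from CHBr3 and divalent chromium adds to the non-enolisable aldehyde and eliminates to the E-bromoalkene (E favoured by the quaternary neighbour), while CrBr2 avoids Br/Cl exchange and tolerates the free hydroxyl.

Step 2
Reactants: 2 (3E)-4-bromo-2,2-dimethylbut-3-en-1-ol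
Product: 3 (1E,4R)-1-bromo-3,3-dimethylhepta-1,6-dien-4-ol
Conditions: allyl acetate, [Ir(cod)Cl]2, (R)-BINAP (antipode chosen to give 4R), 4-chloro-3-nitrobenzoic acid, Cs2CO3, THF, 100 °C
Reagents that add atoms: allyl acetate CC(=O)OCC=C
Why: Krische transfer-hydrogenative carbonyl allylation from the alcohol oxidation level, in which the neopentyl alcohol is dehydrogenated to the non-enolisable aldehyde and the cyclometallated allyliridium complex adds through a closed chair transition state, so the catalyst sets the 4R carbinol (future C1); the vinyl bromide is not expected to add oxidatively to the trivalent iridium species.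

Step 3
Reactants: 3 (1E,4R)-1-bromo-3,3-dimethylhepta-1,6-dien-4-ol
Product: 4 {[(1E,4R)-1-bromo-3,3-dimethylhepta-1,6-dien-4-yl]oxy}(triethyl)silane
Conditions: Et3SiOTf, 2,6-lutidine, CH2Cl2, −78 °C
Reagents that add atoms: triethylsilyl trifluoromethanesulfonate CC[Si](CC)(CC)OS(=O)(=O)C(F)(F)F
Why: Standard silyl triflate protection of a hindered secondary alcohol, which keeps this oxygen inert until step 9 and touches no stereocentre.

Step 4
Reactants: 4 {[(1E,4R)-1-bromo-3,3-dimethylhepta-1,6-dien-4-yl]oxy}(triethyl)silane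
Product: 5 (3R,5E)-6-bromo-4,4-dimethyl-3-[(triethylsilyl)oxy]hex-5-enal
Conditions: OsO4 (2 mol %), NaIO4, 2,6-lutidine, dioxane/H2O, rt
Reagents that add atoms: sodium periodate [Na+].[O-]I(=O)(=O)=O (aldehyde oxygen, relayed by OsO4)
Why: Lemieux–Johnson oxidative cleavage, in which OsO4 dihydroxylates the electron-rich monosubstituted alkene much faster than the hindered electron-poor bromoalkene and periodate cleaves the diol, with lutidine buffering against silyl loss.

Step 5
Reactants: 6 3-methylcyclopent-2-en-1-one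
Product: 7 1-methyl-3-[(trimethylsilyl)oxy]cyclopenta-1,3-diene
Conditions: LiN(iPr)2, THF, −78 °C; Me3SiCl
Reagents that add atoms: chlorotrimethylsilane C[Si](C)(C)Cl
Why: Kinetic deprotonation of the enone at the alpha-prime carbon and O-silylation give the cross-conjugated 2-silyloxydiene, which is used at once and cold to avoid 1,5-hydrogen shifts.

Step 6
Reactants: 5 (3R,5E)-6-bromo-4,4-dimethyl-3-[(triethylsilyl)oxy]hex-5-enal; 7 1-methyl-3-[(trimethylsilyl)oxy]cyclopenta-1,3-diene
Product: 8 5-{(1R,3R,5E)-6-bromo-1-hydroxy-4,4-dimethyl-3-[(triethylsilyl)oxy]hex-5-en-1-yl}-3-methylcyclopent-2-en-1-one (both epimers at the ring CH)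
Conditions: BF3·OEt2, CH2Cl2, −78 °C; aq NaHCO3
Reagents that add atoms: none
Why: Mukaiyama aldol addition through an open transition state, in which the enol ether terminus attacks the BF3-bound aldehyde anti to the beta-silyloxy group (Evans polar 1,3-induction model) to give the 1,3-anti (R,R) relationship of C3 to C1; the ring CH stays epimerisable and is fixed in step 7.

Step 7
Reactants: 8 5-{(1R,3R,5E)-6-bromo-1-hydroxy-4,4-dimethyl-3-[(triethylsilyl)oxy]hex-5-en-1-yl}-3-methylcyclopent-2-en-1-one
Product: 11 (1R,3R,5E)-6-bromo-1-[(1S)-1,4-dimethyl-2-oxocyclopent-3-en-1-yl]-4,4-dimethyl-3-[(triethylsilyl)oxy]hex-5-en-1-yl 3-methylbutanoate, via dilithium alkoxide dienolate 9 (not isolated), via methylated lithium alkoxide 10 (not isolated)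
Conditions: LiN(iPr)2 (2.2 equiv), THF, −78 to −45 °C; MeI, DMPU; then (Me2CHCH2CO)2O, DMAP, −45 to 0 °C
Reagents that add atoms: iodomethane [CH3]I; 3-methylbutanoic anhydride CC(C)CC(=O)OC(=O)CC(C)C
Why: Fráter–Seebach-type alkylation, in which the chelated dilithium alkoxide–enolate is methylated on the enolate face anti to the side chain of the carbinol carbon, giving the quaternary (S) centre (future C4) with methyl anti to the C3 oxygen; the lithium alkoxide is acylated in the same flask before retro-aldol can scramble it, and the dianion itself cannot retro-aldolise.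

Step 8
Reactants: 11 (1R,3R,5E)-6-bromo-1-[(1S)-1,4-dimethyl-2-oxocyclopent-3-en-1-yl]-4,4-dimethyl-3-[(triethylsilyl)oxy]hex-5-en-1-yl 3-methylbutanoate
Product: 13 (1R,2S,3R,5R,7R,8R,9R)-8-bromo-2,6,6,11-tetramethyl-5,9-bis[(triethylsilyl)oxy]tricyclo[5.4.0.0(2,9)]undec-10-en-3-yl 3-methylbutanoate (bromine endo), via triethylsilyloxy cyclopentadiene 12 (not isolated)
Conditions: Et3SiOTf, Et3N, CH2Cl2, 0 °C to rt; then toluene, BHT, 160 °C, sealed tube
Reagents that add atoms: triethylsilyl trifluoromethanesulfonate CC[Si](CC)(CC)OS(=O)(=O)C(F)(F)F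
Why: Soft enolisation (only gamma hydrogens are left) gives a 5,5-disubstituted 1-silyloxycyclopentadiene that cannot undergo 1,5-hydrogen shifts, and an intramolecular Diels–Alder reaction then closes the norbornene and the seven-membered ring together; the tether forces addition to its own diene face and the exo position at C10, so the E alkene places bromine endo, and the ortho rule plus the clash between CMe2 and the silyloxy terminus send the bromine-bearing carbon to the silyloxy terminus.

Step 9
Reactants: 13 (1R,2S,3R,5R,7R,8R,9R)-8-bromo-2,6,6,11-tetramethyl-5,9-bis[(triethylsilyl)oxy]tricyclo[5.4.0.0(2,9)]undec-10-en-3-yl 3-methylbutanoate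
Product: 15 (1R,2S,4R,6R,7R,8R)-4-hydroxy-3,3,7,11-tetramethyl-9-oxotricyclo[5.4.0.0(2,8)]undec-10-en-6-yl 3-methylbutanoate, via rearranged enone silyl ether 14 (not isolated)
Conditions: AgBF4, 2,6-di-tert-butylpyridine, CH2Cl2, −40 °C to rt; then HF·pyridine, THF, 0 °C
Reagents that add atoms: none
Why: Proposed new method: silver pulls off the endo bromide while the antiperiplanar one-carbon bridge bond (C4–C6) migrates to C5 with inversion there and retention at C4, and the resulting silyloxy-stabilised allyl cation loses the silyl group to give the enone, so the norbornene contracts to the cyclobutane-containing bicyclo[3.1.1]heptenone (only the bridge bond is anti to an endo leaving group, and no anti hydrogen is available for elimination); the closest known chemistry is semipinacol and Tiffeneau-type halohydrin ring contraction and silver-promoted silyl-semipinacol shifts, and HF·pyridine then frees the C1 hydroxyl without base so the isovalerate does not migrate.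

Step 10
Reactants: 15 (1R,2S,4R,6R,7R,8R)-4-hydroxy-3,3,7,11-tetramethyl-9-oxotricyclo[5.4.0.0(2,8)]undec-10-en-6-yl 3-methylbutanoate
Product: 16 (1R,2S,4R,6R,7R,8R)-3,3,7,11-tetramethyl-6-[(3-methylbutanoyl)oxy]-9-oxotricyclo[5.4.0.0(2,8)]undec-10-en-4-yl 3-methylbut-2-enoate
Conditions: 3-methylbut-2-enoyl chloride, pyridine, DMAP, CH2Cl2, 0 °C to rt
Reagents that add atoms: 3-methylbut-2-enoyl chloride CC(C)=CC(Cl)=O
Why: DMAP-catalysed acylation of the one remaining (hindered, secondary) alcohol, whose trans relationship to the C3 ester across the rigid ring disfavours acyl migration; no stereocentre is touched.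

**Compound list**
1 | 3-hydroxy-2,2-dimethylpropanal | OCC(C)(C)C=O | starting material
2 | (3E)-4-bromo-2,2-dimethylbut-3-en-1-ol | OCC(C)(C)/C=C/Br | intermediate
3 | (1E,4R)-1-bromo-3,3-dimethylhepta-1,6-dien-4-ol | C=CC[C@@H](O)C(C)(C)/C=C/Br | intermediate
4 | {[(1E,4R)-1-bromo-3,3-dimethylhepta-1,6-dien-4-yl]oxy}(triethyl)silane | C=CC[C@@H](O[Si](CC)(CC)CC)C(C)(C)/C=C/Br | intermediate
5 | (3R,5E)-6-bromo-4,4-dimethyl-3-[(triethylsilyl)oxy]hex-5-enal | O=CC[C@@H](O[Si](CC)(CC)CC)C(C)(C)/C=C/Br | intermediate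
6 | 3-methylcyclopent-2-en-1-one | CC1=CC(=O)CC1 | starting material
7 | 1-methyl-3-[(trimethylsilyl)oxy]cyclopenta-1,3-diene | CC1=CC(O[Si](C)(C)C)=CC1 | intermediate
8 | 5-{(1R,3R,5E)-6-bromo-1-hydroxy-4,4-dimethyl-3-[(triethylsilyl)oxy]hex-5-en-1-yl}-3-methylcyclopent-2-en-1-one (both epimers at the ring CH) | CC1=CC(=O)C(C1)[C@H](O)C[C@@H](O[Si](CC)(CC)CC)C(C)(C)/C=C/Br | intermediate
9 | dilithium alkoxide dienolate of 8 | CC1=CC([O-])=C(C1)[C@H]([O-])C[C@@H](O[Si](CC)(CC)CC)C(C)(C)/C=C/Br.[Li+].[Li+] | intermediate (not isolated)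
10 | lithium alkoxide of the C-methylated hydroxy ketone | CC1=CC(=O)[C@@](C)(C1)[C@H]([O-])C[C@@H](O[Si](CC)(CC)CC)C(C)(C)/C=C/Br.[Li+] | intermediate (not isolated)
11 | (1R,3R,5E)-6-bromo-1-[(1S)-1,4-dimethyl-2-oxocyclopent-3-en-1-yl]-4,4-dimethyl-3-[(triethylsilyl)oxy]hex-5-en-1-yl 3-methylbutanoate | CC1=CC(=O)[C@@](C)(C1)[C@H](OC(=O)CC(C)C)C[C@@H](O[Si](CC)(CC)CC)C(C)(C)/C=C/Br | intermediate
12 | (1R,3R,5E)-6-bromo-1-{(1S)-1,3-dimethyl-5-[(triethylsilyl)oxy]cyclopenta-2,4-dien-1-yl}-4,4-dimethyl-3-[(triethylsilyl)oxy]hex-5-en-1-yl 3-methylbutanoate | CC1=C[C@@](C)([C@H](OC(=O)CC(C)C)C[C@@H](O[Si](CC)(CC)CC)C(C)(C)/C=C/Br)C(O[Si](CC)(CC)CC)=C1 | intermediate (not isolated)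
13 | (1R,2S,3R,5R,7R,8R,9R)-8-bromo-2,6,6,11-tetramethyl-5,9-bis[(triethylsilyl)oxy]tricyclo[5.4.0.0(2,9)]undec-10-en-3-yl 3-methylbutanoate (Br endo, syn to the alkene) | CC[Si](CC)(CC)O[C@@]12C=C(C)[C@H]3[C@@H]([C@H]1Br)C(C)(C)[C@H](O[Si](CC)(CC)CC)C[C@@H](OC(=O)CC(C)C)[C@@]23C | intermediate
14 | (1R,2S,4R,6R,7R,8R)-3,3,7,11-tetramethyl-9-oxo-4-[(triethylsilyl)oxy]tricyclo[5.4.0.0(2,8)]undec-10-en-6-yl 3-methylbutanoate | CC[Si](CC)(CC)O[C@@H]1C[C@@H](OC(=O)CC(C)C)[C@@]2(C)[C@@H]3C(=O)C=C(C)[C@H]2[C@@H]3C1(C)C | intermediate (not isolated)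
15 | (1R,2S,4R,6R,7R,8R)-4-hydroxy-3,3,7,11-tetramethyl-9-oxotricyclo[5.4.0.0(2,8)]undec-10-en-6-yl 3-methylbutanoate | O[C@@H]1C[C@@H](OC(=O)CC(C)C)[C@@]2(C)[C@@H]3C(=O)C=C(C)[C@H]2[C@@H]3C1(C)C | intermediate
16 | (1R,2S,4R,6R,7R,8R)-3,3,7,11-tetramethyl-6-[(3-methylbutanoyl)oxy]-9-oxotricyclo[5.4.0.0(2,8)]undec-10-en-4-yl 3-methylbut-2-enoate (CNP0214473.1) | CC(C)=CC(=O)O[C@@H]1C[C@@H](OC(=O)CC(C)C)[C@@]2(C)[C@@H]3C(=O)C=C(C)[C@H]2[C@@H]3C1(C)C | target

**Totals**
Total steps: 10. Longest linear sequence: 9 (steps 1–4 and 6–10; step 5 is the side branch).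

**Three steps most likely to fail, each with a fallback**

Step 8 (intramolecular Diels–Alder). The bromoalkene is unactivated and sits next to a quaternary carbon, so the cycloaddition may need temperatures at which the silyloxydiene degrades, and the regiochemistry rests on the ortho rule and sterics only. The fallback sets out from 11 and activates the dienophile. Copper-catalysed coupling with sodium benzenesulfinate (CuI, (S)-proline, DMSO, 90 °C) replaces bromine with retention of alkene geometry and gives the (E)-vinyl sulfone F1. The same silyl triflate enolisation and a much milder cycloaddition (sulfonyl carbon bonding to the silyloxy terminus, sulfonyl endo) give the sulfonyl cycloadduct F2. Et2AlCl then expels benzenesulfinate with the same antiperiplanar bridge shift (hydroxy-sulfone pinacol-type rearrangement), and HF·pyridine removes the remaining silyl ether, which returns to the route at 15.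

Step 9 (ring-contracting 1,2-shift). The cationic, silver-triggered shift may lose to Wagner–Meerwein scrambling or to capture of the cation. The fallback sets out from 13 and reverses the polarity of the rearrangement. HF·pyridine removes both silyl ethers to give the bromo diol F3, and its magnesium alkoxide (t-BuMgCl, 2.1 equiv, toluene, 0 to 60 °C) undergoes an anionic Tiffeneau-type halohydrin ring contraction (alkoxide push, magnesium-assisted bromide loss). This returns to the route at 15.

Step 7 (aldolate-directed methylation). The lithium aldolate can undergo retro-aldol cleavage, the 1,3-related silyl group can migrate, and the new quaternary centre is crowded. The fallback sets out from 5 and changes the order of bond formation. Ketone 6 is methylated first (LiN(iPr)2, MeI) to 3,5-dimethylcyclopent-2-en-1-one F4, which is converted (LiN(iPr)2, Me3SiCl) into the tetrasubstituted silyl dienol ether F5. A BF3·OEt2 Mukaiyama aldol of F5 with 5 then forms the C3–C4 bond and the quaternary centre in one step. This gives the quaternary hydroxy ketone F6, but the methyl-versus-ring-CH2 selectivity of that open transition state is not predictable, so the C4 epimer has to be removed by chromatography. Acylation with 3-methylbutanoic anhydride and DMAP returns to the route at 11.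

**Further compounds**
F1 | step 8 | (1R,3R,5E)-1-[(1S)-1,4-dimethyl-2-oxocyclopent-3-en-1-yl]-4,4-dimethyl-6-(phenylsulfonyl)-3-[(triethylsilyl)oxy]hex-5-en-1-yl 3-methylbutanoate | CC1=CC(=O)[C@@](C)(C1)[C@H](OC(=O)CC(C)C)C[C@@H](O[Si](CC)(CC)CC)C(C)(C)/C=C/S(=O)(=O)c1ccccc1
F2 | step 8 | (1R,2S,3R,5R,7R,8R,9R)-2,6,6,11-tetramethyl-8-(phenylsulfonyl)-5,9-bis[(triethylsilyl)oxy]tricyclo[5.4.0.0(2,9)]undec-10-en-3-yl 3-methylbutanoate | CC[Si](CC)(CC)O[C@@]12C=C(C)[C@H]3[C@@H]([C@H]1S(=O)(=O)c1ccccc1)C(C)(C)[C@H](O[Si](CC)(CC)CC)C[C@@H](OC(=O)CC(C)C)[C@@]23C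
F3 | step 9 | (1R,2S,3R,5R,7R,8R,9R)-8-bromo-5,9-dihydroxy-2,6,6,11-tetramethyltricyclo[5.4.0.0(2,9)]undec-10-en-3-yl 3-methylbutanoate | O[C@@]12C=C(C)[C@H]3[C@@H]([C@H]1Br)C(C)(C)[C@H](O)C[C@@H](OC(=O)CC(C)C)[C@@]23C
F4 | step 7 | 3,5-dimethylcyclopent-2-en-1-one (racemic) | CC1CC(C)=CC1=O
F5 | step 7 | 1,4-dimethyl-2-[(trimethylsilyl)oxy]cyclopenta-1,3-diene | CC1=CC(O[Si](C)(C)C)=C(C)C1
F6 | step 7 | (5S)-5-{(1R,3R,5E)-6-bromo-1-hydroxy-4,4-dimethyl-3-[(triethylsilyl)oxy]hex-5-en-1-yl}-3,5-dimethylcyclopent-2-en-1-one | CC1=CC(=O)[C@@](C)(C1)[C@H](O)C[C@@H](O[Si](CC)(CC)CC)C(C)(C)/C=C/Br
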